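## The problem

Sikokianin B (15) is a 3,3''-biflavanone: two 5,7-dihydroxychroman-4-ones joined by a single bond between C3 and C3''. The 2-aryl group is 4-methoxyphenyl in unit 1 and 4-hydroxyphenyl in unit 2. The four stereocentres C2, C3, C3'' and C2'' are contiguous; unit 1 is 2,3-trans (2R,3S) and unit 2 is 2,3-cis (2''R,3''R). Within a unit C2 can direct C3 (trans by equilibration, cis by protonation of the ring enolate anti to the aryl group), but the units communicate only through the C3–C3'' bond, so the like sense of C2 and C2'' must come from a reagent. All four centres are labile: C3 and C3'' are alpha to ketones, C2 and C2'' are lost by retro-oxa-Michael opening in base, and C2'' can also open through a quinone methide because its aryl group has a free para hydroxyl. The cis unit therefore has to be formed last, under kinetic control, and kept away from base, and the five free phenols and electron-rich rings A exclude strong oxidants and strong Lewis acids late in the route. The enabling feature is that ring A of unit 1 (C4a to C8a) and ring A of unit 2 (C4a'' to C8a'') are both 2-acylphloroglucinols, the aromatic form of a tetraketide chain with local twofold symmetry. Either ortho hydroxyl can become O1 or O1'', so both rings can be built from open chains by Claisen cyclisation with no regiochemical question and no protecting groups on ring A.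

## Retrosynthesis

**Ring C ether bonds.** Cutting O1–C2 and O1''–C2'' of 15 in the retro-oxa-Michael sense leads through monoflavanone 14 to the E,E-bichalcone 13, an achiral isomer of the target. The neighbouring cut at C3–C3'' (oxidative coupling of two different flavanone enolates) would give homo- and heterodimers statistically and offers no hold on C3 or C3''. All four stereocentres are removed in this one cut and no protecting group is left. The forward reaction must close unit 1 first, with the same facial sense at both enones, with C3 equilibrated to trans and C3'' protonated kinetically to cis. The free phenol of ring B in unit 2 is the switch: as a phenoxide it turns its own enone off.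

**Ring A carbon–carbon bonds.** Cutting C4a–C8a and C4a''–C8a'' of 13 opens both phloroglucinol rings to the bis(3,5,7-triketo ester) 11; the forward step passes through the MOM ether 12, which is cleaved in the acidic finish. The neighbouring cut at C4–C4a (acylation of a phloroglucinol by a hindered diacid derivative) would need six phenol protections or a strong Lewis acid. The Claisen route instead delivers the three oxygens and the acyl group of each ring unprotected. The precursor 11 has no ring A, no stereocentre and no acidic C–H on its dibenzylidene core. The forward reaction must choose Claisen over aldol closure in both arms. The ring B phenol is carried as a MOM ether up to this point because a free phenoxide would deactivate its own ester in the acylation before it; a benzyl ether is excluded because its hydrogenolysis is incompatible with the chalcone alkenes.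

**Second acyl–methylene bond.** Cutting C4''–C4a'' of 11 gives the mono(triketo ester) 10, which keeps a methyl ester on the 4-(methoxymethoxy)benzylidene carbon, and methyl 3,5-dioxohexanoate 9. All six carbons of ring A of unit 2 then come from one commercial reagent. The forward reaction is a C-acylation of the trianion of 9 at its terminal carbon by a hindered conjugated ester, 1,2 and not 1,4, on a substrate that is itself a polyanion under the conditions.

**First acyl–methylene bond.** Cutting C4–C4a of 10 gives the acyl imidazolide 8 and a second molecule of 9. Attaching both arms at once to a symmetric diester would leave the slower second acylation to an unobserved polyanionic intermediate and would pass through two regioisomeric half-way compounds. The half ester 7 already has its two carboxyl groups differentiated, the free acid on the 4-methoxybenzylidene carbon and the methyl ester on the other, and 8 is its activated form. Each arm is therefore attached in its own operation, each consuming one molecule of 9, and 10 is a single regioisomer. The forward reaction requires the N-acylimidazole to react at −78 °C, where the methyl ester is inert.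

**Second benzylidene.** Cutting the C2''=C3'' alkene of 7 gives the benzylidenesuccinate 4 and 4-(methoxymethoxy)benzaldehyde 6, made from 4-hydroxybenzaldehyde 5. A Stobbe condensation stops cleanly after one aldehyde, which is what makes the unsymmetrical diene accessible, and it leaves the free acid on the carbon that already carried the first benzylidene. It must give the E alkene.

**First benzylidene.** Cutting the C2=C3 alkene of 4 (through the half ester 3) gives dimethyl succinate 1 and 4-methoxybenzaldehyde 2. The C3–C3'' bond of the target is thus the central bond of succinate, bought and never made.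

## Roads not taken

**Alternative 1:** carbene C–H insertion, cutting C2''–C3''. A unit 1 flavanone already holding C2 and C3 carries at C3 a diazo(aroyl)methyl group (diazoketone A2). Rh2(S-PTTL)4, dirhodium tetrakis[N-phthaloyl-(S)-tert-leucinate], would turn it into a carbene that inserts into the O1''–CH2–aryl C–H bond and closes ring C of unit 2 as the cis isomer, giving protected sikokianin B A1.
- Merits: the cis unit is made by an irreversible C–C bond formation under catalyst control and never passes through an enolate. In that respect it is more secure than a kinetic protonation.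
- Weak points: the carbene carbon has the C3–H of unit 1 in the beta position, and a 1,2-hydride shift that destroys the carbene is the usual fate of alpha-alkyl diazoketones. The six-membered insertion competes with oxonium ylide formation at O1''. Unit 1 must be made enantiopure and keep C3 through acylation and diazo transfer. Four benzyl ethers and a silyl ether must be put on and taken off.
- Comparison: the chosen plan is weaker on stereochemical security of the cis unit. Against that it sets an achiral precursor, no protection on ring A and a much shorter sequence.

**Alternative 2:** ortho-quinone methide cycloaddition, cutting C3–C4 and O1–C2. A chiral phosphoric acid such as (R)-3,3'-bis(2,4,6-triisopropylphenyl)-1,1'-binaphthyl-2,2'-diyl hydrogen phosphate would ionise benzylic alcohol A5 to an ortho-quinone methide, which adds (4+2) across the E alkene of 3-styrylflavone A4 to give trans-flavan A3.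
- Merits: it is convergent, and the trans relation of unit 1 comes from alkene geometry instead of an equilibrium. That is better than the chosen plan on that point.
- Weak points: A3 has the wrong oxidation level twice. C4 is a methylene that must be oxidised in the presence of five benzyl ethers and the C2 benzylic ether. Unit 2 is a flavone whose tetrasubstituted C2''=C3'' bond must be reduced syn, on one face, without over-reduction. An unsubstituted quinone methide from a primary benzylic alcohol is also hard to generate and to control with a chiral acid.
- Comparison: the chosen plan is redox-neutral once the skeleton stands (its last step is an isomerisation) and needs no benzyl ethers. It gives up the convergence.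

**Alternative 3:** intramolecular Stetter closure, cutting C3–C4. A chiral triazolium salt such as cis-2-(pentafluorophenyl)-5a,10b-dihydro-4H,6H-indeno[2,1-b][1,2,4]triazolo[4,3-d][1,4]oxazin-2-ium tetrafluoroborate (enantiomer chosen for the 3S ketone), with a weak base, would convert the ring A aldehyde of Z-alkylidene flavanone A7 into an acyl anion equivalent. This adds to C3 of the exocyclic enone, closes ring C of unit 1 and delivers a proton to C3'', giving pentabenzyl sikokianin B A6.
- Merits: the salicylaldehyde-ether Stetter closure to chroman-4-ones is the best precedented key step of the four roads, and C3 is set by irreversible C–C bond formation. On both counts it is better than the chosen plan.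
- Weak points: A7 must already hold C2 and C2''. C2 is an allylic, benzylic aryl ether carbon. Under the basic carbene conditions the exocyclic alkene of A7 tends to migrate into the ring, which erases C2'' and the acceptor. The acceptor is a trisubstituted enone. Making A7 needs a Z-selective condensation with a configurationally fragile alpha-aryloxy aldehyde, and five benzyl ethers.
- Comparison: the chosen plan answers with a stable, achiral, protecting-group-light precursor from commodity materials and with all stereochemistry postponed to the final step. It accepts a less secure final step.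

Key step: step 8

Assumption: the quinine-derived thiourea named in step 9 is taken to give the 2R sense of closure; if the sense proves to be the opposite, its quinidine-derived pseudoenantiomer is used in the same way.

## Route

Step 1
Reactants: 1 dimethyl succinate; 2 4-methoxybenzaldehyde
Product: 3 (E)-3-(methoxycarbonyl)-4-(4-methoxyphenyl)but-3-enoic acid
Conditions: NaOMe, MeOH, reflux; then 1 M HCl, 0 °C
Reagents that add atoms: none
Why: Stobbe condensation: the succinate enolate adds to the aldehyde, the alkoxide lactonises onto the distal ester, and E1cB opening of the lactone gives the half ester, whose carboxylate prevents a second condensation. The E alkene (aryl trans to the ester) is the favoured outcome of the elimination.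

Step 2
Reactants: 3 (E)-3-(methoxycarbonyl)-4-(4-methoxyphenyl)but-3-enoic acid
Product: 4 dimethyl (E)-2-(4-methoxybenzylidene)succinate
Conditions: MeI, K2CO3, DMF, rt
Reagents that add atoms: iodomethane, CI
Why: SN2 O-alkylation of the carboxylate restores the diester without touching the alkene geometry.

Step 3
Reactants: 5 4-hydroxybenzaldehyde
Product: 6 4-(methoxymethoxy)benzaldehyde
Conditions: MOMCl, iPr2NEt, CH2Cl2, 0 °C to rt
Reagents that add atoms: chloromethyl methyl ether, COCCl
Why: O-alkylation of the phenol gives an acetal ether that withstands alkoxide, LiN(iPr)2 and Mg(OMe)2. It keeps a phenoxide from deactivating the aldehyde in step 4 and the neighbouring ester in step 7.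

Step 4
Reactants: 4 dimethyl (E)-2-(4-methoxybenzylidene)succinate; 6 4-(methoxymethoxy)benzaldehyde
Product: 7 (2E,3E)-3-(methoxycarbonyl)-2-(4-methoxybenzylidene)-4-[4-(methoxymethoxy)phenyl]but-3-enoic acid
Conditions: NaOMe, MeOH, reflux; then 1 M HCl, 0 °C, to pH 3
Reagents that add atoms: none
Why: Second Stobbe condensation: the activated methylene of 4 adds to 6, lactonisation onto the ester of the anisylidene carbon and E1cB opening leave the free acid there, which is the handle used in step 5, and give the E,E-diene, the favoured isomer of dibenzylidenesuccinates. The MOM ether survives the brief cold acidification.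

Step 5
Reactants: 7 (2E,3E)-3-(methoxycarbonyl)-2-(4-methoxybenzylidene)-4-[4-(methoxymethoxy)phenyl]but-3-enoic acid
Product: 8 methyl (2E,3E)-3-(imidazol-1-ylcarbonyl)-4-(4-methoxyphenyl)-2-[4-(methoxymethoxy)benzylidene]but-3-enoate
Conditions: carbonyldiimidazole (1.2 equiv.), THF, rt; CH2Cl2, ice-water wash
Reagents that add atoms: carbonyldiimidazole, O=C(n1ccnc1)n1ccnc1
Why: Carboxylic acid activation as the N-acylimidazole: the carboxylate attacks the reagent and the mixed anhydride collapses with loss of CO2. The neutral conditions leave the methyl ester, the MOM ether and both E alkenes untouched, and washing out the imidazole removes an N–H acid that would consume trianion in step 6.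

Step 6
Reactants: 8 methyl (2E,3E)-3-(imidazol-1-ylcarbonyl)-4-(4-methoxyphenyl)-2-[4-(methoxymethoxy)benzylidene]but-3-enoate; 9 methyl 3,5-dioxohexanoate
Product: 10 dimethyl (8E,9E)-8-(4-methoxybenzylidene)-9-[4-(methoxymethoxy)benzylidene]-3,5,7-trioxodecanedioate
Conditions: 9 (2.2 equiv.), LiN(iPr)2 (6.6 equiv.), THF, −78 to 0 °C; then 8, −78 °C; AcOH, −78 °C
Reagents that add atoms: none
Why: Claisen-type C-acylation of a 1,3,5-tricarbonyl trianion: the terminal carbanion of the trianion of 9, its most basic and least hindered site, attacks the N-acylimidazole 1,2 and imidazolide leaves, at a temperature at which the hindered, conjugated methyl ester next to it does not react. The second equivalent of trianion deprotonates the new methylene; no stereocentre is formed and the E,E-diene has no enolisable hydrogen.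

Step 7
Reactants: 10 dimethyl (8E,9E)-8-(4-methoxybenzylidene)-9-[4-(methoxymethoxy)benzylidene]-3,5,7-trioxodecanedioate; 9 methyl 3,5-dioxohexanoate
Product: 11 dimethyl (8E,9E)-8-(4-methoxybenzylidene)-9-[4-(methoxymethoxy)benzylidene]-3,5,7,10,12,14-hexaoxohexadecanedioate
Conditions: 10, LiN(iPr)2 (3 equiv.), THF, −78 °C; added to 9 (3 equiv.) and LiN(iPr)2 (9 equiv.), THF, 0 °C to rt; AcOH, −78 °C
Reagents that add atoms: none
Why: The same Claisen-type C-acylation with the methyl ester as acyl donor: 10 is first converted into its trilithio salt so that its three acidic methylenes do not protonate the nucleophile, then the terminal carbanion of the trianion of 9 attacks the ester carbonyl 1,2 and methoxide leaves. The stabilised beta-dicarbonyl carbanions of the first arm are far weaker nucleophiles than this terminal carbanion, which should hold back closure of the first arm onto the neighbouring ester.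

Step 8
Reactants: 11 dimethyl (8E,9E)-8-(4-methoxybenzylidene)-9-[4-(methoxymethoxy)benzylidene]-3,5,7,10,12,14-hexaoxohexadecanedioate
Product: 13 (2E,3E)-2-(4-hydroxybenzylidene)-3-(4-methoxybenzylidene)-1,4-bis(2,4,6-trihydroxyphenyl)butane-1,4-dione, via MOM-protected bichalcone 12 (not isolated)
Conditions: Mg(OMe)2 (8 equiv.), MeOH, 50 °C, argon, dark; then HCl in MeOH (excess), 0 °C to rt
Reagents that add atoms: none
Why: Mg(OMe)2 converts each 3,5,7-triketo ester arm into a chelated magnesium polyenolate in which the ketone carbonyls are masked as enolates and the terminal ester is the only electrophile. The carbanion at C4a (the methylene between the C4 and C5 carbonyls) attacks the C8a ester carbonyl, methoxide leaves and the 2-acylcyclohexane-1,3,5-trione enolises to the 2-acylphloroglucinol; the second arm does the same at C4a''–C8a''. The closest known reaction is the base-induced Claisen (Dieckmann-type) cyclisation of 3,5,7-triketo esters to acylphloroglucinols, the laboratory counterpart of chalcone synthase. Each ring A closes in the 6-exo-trig mode, an enolate carbon onto an exocyclic ester carbonyl. No stereocentre is formed, and the E,E geometry set in steps 1 and 4 is carried through because the dibenzylidene core has no acidic C–H. The step needs Claisen over aldol chemoselectivity in both arms: attack of C8 on the C4 ketone is held back because C4 is an alpha-branched, cross-conjugated, enolate-masked carbonyl shielded by the dibenzylidene unit, and magnesium chelation folds the chain for the Claisen closure. Cold methanolic HCl then frees the polyphenol 12 from magnesium and cleaves its aryl MOM ether, conditions under which 2'-hydroxychalcones close only slowly.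

Step 9
Reactants: 13 (2E,3E)-2-(4-hydroxybenzylidene)-3-(4-methoxybenzylidene)-1,4-bis(2,4,6-trihydroxyphenyl)butane-1,4-dione
Product: 15 sikokianin B [(2R,3S)-5,7-dihydroxy-3-[(2R,3R)-5,7-dihydroxy-2-(4-hydroxyphenyl)-4-oxochroman-3-yl]-2-(4-methoxyphenyl)chroman-4-one], via monoflavanone 14 (not isolated)
Conditions: 1-[3,5-bis(trifluoromethyl)phenyl]-3-[(8α,9S)-6'-methoxycinchonan-9-yl]thiourea (20 mol %), DBU (3.0 equiv.), THF, −20 °C; then AcOH (3.1 equiv.), −40 to −20 °C; pH 4 citrate buffer
Reagents that add atoms: none
Why: Proposed new method: with the ring B phenol of unit 2 and the two ring A hydroxyls para to the carbonyls held as amidinium phenoxides, only the 4-methoxyphenyl enone stays electrophilic, so the bifunctional amine-thiourea closes unit 1 first by a 6-endo-trig oxa-Michael addition that sets C2 as R by catalyst control, while C3 of 14, whose anion is a cross-conjugated dienolate, equilibrates to the 2,3-trans (3S) arrangement. Acetic acid then returns the unit 2 phenol to its neutral form, the same catalyst closes the second ring with the same facial sense (C2'' R), and the ring enolate is protonated at C3'' anti to the pseudoaxial C2'' aryl group to give the 2'',3''-cis (3''R) arrangement, which the cold buffered medium should not equilibrate. The closest known reaction type is the cinchona amine or amine-thiourea catalysed enantioselective intramolecular oxa-Michael addition of 2'-hydroxyaryl alpha-substituted enones, which gives cis-2,3-disubstituted chroman-4-ones by kinetic protonation; its ordered twofold use on a bis-enone is new.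

## Compound list

1 | dimethyl succinate | COC(=O)CCC(=O)OC | starting material
2 | 4-methoxybenzaldehyde | COc1ccc(C=O)cc1 | starting material
3 | (E)-3-(methoxycarbonyl)-4-(4-methoxyphenyl)but-3-enoic acid | COC(=O)/C(=C/c1ccc(OC)cc1)CC(=O)O | intermediate
4 | dimethyl (E)-2-(4-methoxybenzylidene)succinate | COC(=O)/C(=C/c1ccc(OC)cc1)CC(=O)OC | intermediate
5 | 4-hydroxybenzaldehyde | O=Cc1ccc(O)cc1 | starting material
6 | 4-(methoxymethoxy)benzaldehyde | COCOc1ccc(C=O)cc1 | intermediate
7 | (2E,3E)-3-(methoxycarbonyl)-2-(4-methoxybenzylidene)-4-[4-(methoxymethoxy)phenyl]but-3-enoic acid | OC(=O)/C(=C/c1ccc(OC)cc1)C(=C/c1ccc(OCOC)cc1)\C(=O)OC | intermediate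
8 | methyl (2E,3E)-3-(imidazol-1-ylcarbonyl)-4-(4-methoxyphenyl)-2-[4-(methoxymethoxy)benzylidene]but-3-enoate | O=C(n1ccnc1)/C(=C/c1ccc(OC)cc1)C(=C/c1ccc(OCOC)cc1)\C(=O)OC | intermediate
9 | methyl 3,5-dioxohexanoate | COC(=O)CC(=O)CC(C)=O | starting material
10 | dimethyl (8E,9E)-8-(4-methoxybenzylidene)-9-[4-(methoxymethoxy)benzylidene]-3,5,7-trioxodecanedioate | COC(=O)CC(=O)CC(=O)CC(=O)/C(=C/c1ccc(OC)cc1)C(=C/c1ccc(OCOC)cc1)\C(=O)OC | intermediate
11 | dimethyl (8E,9E)-8-(4-methoxybenzylidene)-9-[4-(methoxymethoxy)benzylidene]-3,5,7,10,12,14-hexaoxohexadecanedioate | COC(=O)CC(=O)CC(=O)CC(=O)/C(=C/c1ccc(OC)cc1)C(=C/c1ccc(OCOC)cc1)\C(=O)CC(=O)CC(=O)CC(=O)OC | intermediate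
12 | (2E,3E)-2-(4-methoxybenzylidene)-3-[4-(methoxymethoxy)benzylidene]-1,4-bis(2,4,6-trihydroxyphenyl)butane-1,4-dione | COc1ccc(/C=C(C(=O)c2c(O)cc(O)cc2O)\C(=C/c2ccc(OCOC)cc2)C(=O)c2c(O)cc(O)cc2O)cc1 | intermediate (not isolated)
13 | (2E,3E)-2-(4-hydroxybenzylidene)-3-(4-methoxybenzylidene)-1,4-bis(2,4,6-trihydroxyphenyl)butane-1,4-dione | COc1ccc(/C=C(C(=O)c2c(O)cc(O)cc2O)\C(=C/c2ccc(O)cc2)C(=O)c2c(O)cc(O)cc2O)cc1 | intermediate
14 | (2R,3S)-5,7-dihydroxy-3-[(E)-1-(4-hydroxyphenyl)-3-oxo-3-(2,4,6-trihydroxyphenyl)prop-1-en-2-yl]-2-(4-methoxyphenyl)chroman-4-one | COc1ccc([C@@H]2Oc3cc(O)cc(O)c3C(=O)[C@H]2\C(=C/c2ccc(O)cc2)C(=O)c2c(O)cc(O)cc2O)cc1 | intermediate (not isolated)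
15 | sikokianin B, (2R,3S)-5,7-dihydroxy-3-[(2R,3R)-5,7-dihydroxy-2-(4-hydroxyphenyl)-4-oxochroman-3-yl]-2-(4-methoxyphenyl)chroman-4-one | COc1ccc([C@@H]2Oc3cc(O)cc(O)c3C(=O)[C@H]2[C@H]2C(=O)c3c(O)cc(O)cc3O[C@H]2c2ccc(O)cc2)cc1 | target

## Step count and least certain steps

Total steps: 9. Longest linear sequence: 8 steps (steps 1, 2, 4, 5, 6, 7, 8 and 9); step 3 is a one-step side branch.

**Step 9 (proposed new method).**
- What may go wrong: enantiocontrol in the first closure may be lost to an uncatalysed cyclisation mediated by the stoichiometric phenoxides, and the order of closure may be lost if the unit 2 phenol is incompletely ionised. The cis unit may later epimerise, at C3'' by enolisation or at C2'' by the quinone-methide ring opening that its free 4-hydroxyphenyl group allows. Gamma-protonation of the dienolate of 14 at C2'' is a further leak.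
- Fallback, known chemistry, from 13 back to 15: 13 is cyclised without a chiral catalyst in two stages. In carbonate buffer (pH about 10, aqueous MeOH, 0 °C) the unit 2 phenoxide keeps its enone inert while unit 1 closes and equilibrates, giving the racemic trans-monoflavanone F1. At pH 7 (phosphate, 0 °C) unit 2 then closes with kinetic protonation. The diastereomeric racemates are separated by reversed-phase chromatography to give racemic sikokianin B F2, which is resolved by preparative HPLC on a cellulose tris(3,5-dimethylphenylcarbamate) phase to give 15.

**Step 8 (key step).**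
- What may go wrong: aldol-mode closure (C8 onto C4) in one or both arms, or conjugate addition of a chain carbanion to a benzylidene carbon, since the same polyenolate can take each path and both arms must choose correctly. Premature, uncatalysed ring closure of the chalcone units, in the methoxide medium or during the acidic MOM cleavage, is a second concern.
- Fallback, from 8 back to 13, giving up ring construction for arene acylation: acyl imidazolide 8 is treated with MeNHOMe·HCl (CH2Cl2, rt) to give the N-methoxy-N-methylamide methyl ester F3, whose remaining ester is converted with MeNHOMe·HCl and iPrMgCl (THF, −20 °C) into the bis(N-methoxy-N-methylamide) F4. 1,3,5-Tris(methoxymethoxy)benzene F5, made from phloroglucinol with MOMCl and iPr2NEt, is lithiated between two of its ether groups with n-BuLi and added twice to F4 to give the heptakis(MOM) bichalcone F6. Cold methanolic HCl cleaves all MOM ethers of F6 and returns 13.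

**Step 7.**
- What may go wrong: stalling of the intermolecular acylation, because the hindered ester sits beside the negative charge of the first arm; intramolecular attack of the first arm's C4a carbanion on that ester (a five-membered closure across the diene); proton transfer from the product; and 1,4-addition to a benzylidene carbon.
- Fallback, from 10 back to 11, building the second arm in two carbon–carbon bond formations: the methyl ester of 10, as its trilithio salt, acylates the terminal carbon of the dianion of pentane-2,4-dione (LiN(iPr)2, THF), a smaller and less highly charged nucleophile, to give the triketone–triketo ester F7. Full deprotonation of F7 with LiN(iPr)2 and carboxylation with CO2 of the terminal methyl carbanion, the only one not flanked by two carbonyl groups, gives the triketo acid F8. Brief treatment of F8 with CH2N2 in Et2O at 0 °C returns 11.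

**Step 6.**
- What may go wrong: loss of chemoselectivity between the N-acylimidazole and the methyl ester, acylation at oxygen or at one of the stabilised internal carbanions instead of the terminal one, hydrolysis of the imidazolide before use, and 1,4-addition.
- Fallback, from 7 back to 11, giving up the staged acylation: 7 is esterified with MeI and K2CO3 (DMF, rt) to the dimethyl ester F9, which is added to a large excess of the trianion of 9 (LiN(iPr)2, THF, 0 °C to rt). Both esters are then acylated in one flask; the two half-way compounds, 10 and its regioisomer F10, are not isolated and both lead on to 11.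

## Further compounds

F1 | step 9 | racemic trans-monoflavanone (14 and its enantiomer, 1:1) | COc1ccc([C@@H]2Oc3cc(O)cc(O)c3C(=O)[C@H]2\C(=C/c2ccc(O)cc2)C(=O)c2c(O)cc(O)cc2O)cc1.COc1ccc([C@H]2Oc3cc(O)cc(O)c3C(=O)[C@@H]2\C(=C/c2ccc(O)cc2)C(=O)c2c(O)cc(O)cc2O)cc1
F2 | step 9 | racemic sikokianin B (15 and its enantiomer, 1:1) | COc1ccc([C@@H]2Oc3cc(O)cc(O)c3C(=O)[C@H]2[C@H]2C(=O)c3c(O)cc(O)cc3O[C@H]2c2ccc(O)cc2)cc1.COc1ccc([C@H]2Oc3cc(O)cc(O)c3C(=O)[C@@H]2[C@@H]2C(=O)c3c(O)cc(O)cc3O[C@@H]2c2ccc(O)cc2)cc1
F3 | step 8 | methyl (2E,3E)-3-[methoxy(methyl)carbamoyl]-4-(4-methoxyphenyl)-2-[4-(methoxymethoxy)benzylidene]but-3-enoate | CON(C)C(=O)/C(=C/c1ccc(OC)cc1)C(=C/c1ccc(OCOC)cc1)\C(=O)OC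
F4 | step 8 | (2E,3E)-N,N'-dimethoxy-N,N'-dimethyl-2-(4-methoxybenzylidene)-3-[4-(methoxymethoxy)benzylidene]succinamide | CON(C)C(=O)/C(=C/c1ccc(OC)cc1)C(=C/c1ccc(OCOC)cc1)\C(=O)N(C)OC
F5 | step 8 | 1,3,5-tris(methoxymethoxy)benzene | COCOc1cc(OCOC)cc(OCOC)c1
F6 | step 8 | (2E,3E)-2-(4-methoxybenzylidene)-3-[4-(methoxymethoxy)benzylidene]-1,4-bis[2,4,6-tris(methoxymethoxy)phenyl]butane-1,4-dione | COCOc1cc(OCOC)c(C(=O)/C(=C/c2ccc(OC)cc2)C(=C/c2ccc(OCOC)cc2)\C(=O)c2c(OCOC)cc(OCOC)cc2OCOC)c(OCOC)c1
F7 | step 7 | methyl (8E,9E)-8-(4-methoxybenzylidene)-9-[4-(methoxymethoxy)benzylidene]-3,5,7,10,12,14-hexaoxopentadecanoate | COC(=O)CC(=O)CC(=O)CC(=O)/C(=C/c1ccc(OC)cc1)C(=C/c1ccc(OCOC)cc1)\C(=O)CC(=O)CC(C)=O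
F8 | step 7 | (8E,9E)-16-methoxy-9-(4-methoxybenzylidene)-8-[4-(methoxymethoxy)benzylidene]-3,5,7,10,12,14,16-heptaoxohexadecanoic acid | COC(=O)CC(=O)CC(=O)CC(=O)/C(=C/c1ccc(OC)cc1)C(=C/c1ccc(OCOC)cc1)\C(=O)CC(=O)CC(=O)CC(=O)O
F9 | step 6 | dimethyl (2E,3E)-2-(4-methoxybenzylidene)-3-[4-(methoxymethoxy)benzylidene]succinate | COC(=O)/C(=C/c1ccc(OC)cc1)C(=C/c1ccc(OCOC)cc1)\C(=O)OC
F10 | step 6 | dimethyl (8E,9E)-9-(4-methoxybenzylidene)-8-[4-(methoxymethoxy)benzylidene]-3,5,7-trioxodecanedioate | COC(=O)/C(=C/c1ccc(OC)cc1)C(=C/c1ccc(OCOC)cc1)\C(=O)CC(=O)CC(=O)CC(=O)OC
A1 | alternative 1 | protected sikokianin B (5''-O-tert-butyldimethylsilyl; benzyl ethers at O5, O7, O7'' and the ring B oxygen of unit 2) | COc1ccc([C@@H]2Oc3cc(OCc4ccccc4)cc(OCc4ccccc4)c3C(=O)[C@H]2[C@H]2C(=O)c3c(O[Si](C)(C)C(C)(C)C)cc(OCc4ccccc4)cc3O[C@H]2c2ccc(OCc3ccccc3)cc2)cc1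
A2 | alternative 1 | unit 1 flavanone bearing at C3 the diazo(aroyl)methyl group, with the O1'' 4-(benzyloxy)benzyl ether | COc1ccc([C@@H]2Oc3cc(OCc4ccccc4)cc(OCc4ccccc4)c3C(=O)[C@H]2C(=[N+]=[N-])C(=O)c2c(O[Si](C)(C)C(C)(C)C)cc(OCc3ccccc3)cc2OCc2ccc(OCc3ccccc3)cc2)cc1
A3 | alternative 2 | trans-flavan of unit 1 carrying the pentabenzylated unit 2 flavone at C3 | COc1ccc([C@@H]2Oc3cc(OCc4ccccc4)cc(OCc4ccccc4)c3C[C@H]2C2=C(c3ccc(OCc4ccccc4)cc3)Oc3cc(OCc4ccccc4)cc(OCc4ccccc4)c3C2=O)cc1
A4 | alternative 2 | 5,7-bis(benzyloxy)-2-[4-(benzyloxy)phenyl]-3-[(E)-2-(4-methoxyphenyl)ethenyl]-4H-chromen-4-one | COc1ccc(/C=C/C2=C(c3ccc(OCc4ccccc4)cc3)Oc3cc(OCc4ccccc4)cc(OCc4ccccc4)c3C2=O)cc1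
A5 | alternative 2 | 3,5-bis(benzyloxy)-2-(hydroxymethyl)phenol | OCc1c(O)cc(OCc2ccccc2)cc1OCc1ccccc1
A6 | alternative 3 | pentabenzyl sikokianin B | COc1ccc([C@@H]2Oc3cc(OCc4ccccc4)cc(OCc4ccccc4)c3C(=O)[C@H]2[C@H]2C(=O)c3c(OCc4ccccc4)cc(OCc4ccccc4)cc3O[C@H]2c2ccc(OCc3ccccc3)cc2)cc1
A7 | alternative 3 | Z-3-alkylidene flavanone of unit 2 whose alkylidene carbon chain ends in the C2 aryl ether of 2,4-bis(benzyloxy)-6-hydroxybenzaldehyde | COc1ccc([C@H](Oc2cc(OCc3ccccc3)cc(OCc3ccccc3)c2C=O)/C=C2\C(=O)c3c(OCc4ccccc4)cc(OCc4ccccc4)cc3O[C@H]2c2ccc(OCc3ccccc3)cc2)cc1
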